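**Retrosynthetic overview**
- The dihydropyranone ring is closed last: acid removes the silyl groups from a coumarin-3-yl δ-silyloxy-β-diketone and the freed hydroxyl cyclodehydrates onto the coumarin-bound ketone.
- The coumarin C3–C4 bond is the key convergent bond: an intermolecular Knoevenagel-type aldol condensation of a fully substituted salicylaldehyde with a 6-substituted 4-hydroxy-2-pyranone, followed by translactonisation that opens the pyranone to the β-diketone.
- Pyranone fragment: Claisen condensation of the methyl acetoacetate dianion with the Weinreb amide of silylated methyl (R)-3-hydroxybutanoate (source of the R centre), then lactonisation.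
- Salicylaldehyde fragment: aryl Grignard opening of (S)-2-methyloxirane (source of the S centre), two ring C-methylations, demethylation, silylation and ortho-formylation.
- Ring order: 2-pyranone (temporary), then coumarin, then dihydropyranone.

Assumption: 1-bromo-3,5-dimethoxybenzene, (S)-2-methyloxirane, methyl (R)-3-hydroxybutanoate and methyl acetoacetate are bought. The SMILES is read as (2R) at the dihydropyranone carbon and (2S) at the side-chain carbinol. TBS = tert-butyldimethylsilyl, TBSO = tert-butyldimethylsilyloxy.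

**Salicylaldehyde fragment**

Step 1
Reactants: 1 1-bromo-3,5-dimethoxybenzene; 2 (S)-2-methyloxirane
Product: 4 (2S)-1-(3,5-dimethoxyphenyl)propan-2-ol, via Grignard reagent 3 (not isolated)
Conditions: Mg, THF, reflux; then CuI (10 mol %), 2, −30 °C → 0 °C; 1 M HCl
Reagents that add atoms: magnesium, [Mg] (stays in 3 only)
Why: Copper-catalysed Grignard opening of the epoxide at its unsubstituted carbon (SN2) does not touch the C–O stereocentre, so the (S)-carbinol comes directly from the chiral pool.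

Step 2
Reactants: 4 (2S)-1-(3,5-dimethoxyphenyl)propan-2-ol
Product: 6 (2S)-1-(3,5-dimethoxy-4-methylphenyl)propan-2-ol, via dilithio species 5 (not isolated)
Conditions: n-BuLi (2.4 equiv), THF, 0 °C → rt; MeI, −78 °C → 0 °C; then H2O
Reagents that add atoms: n-butyllithium, [Li]CCCC (lithium stays in 5 only); iodomethane, CI
Why: Directed ortho-metalation of the alkoxide takes place at the ring position flanked by both methoxy groups, and the aryllithium is methylated far faster than the lithium alkoxide.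

Step 3
Reactants: 6 (2S)-1-(3,5-dimethoxy-4-methylphenyl)propan-2-ol
Product: 7 (2S)-1-(2-bromo-3,5-dimethoxy-4-methylphenyl)propan-2-ol
Conditions: NBS (1.0 equiv), MeCN, 0 °C
Reagents that add atoms: N-bromosuccinimide, O=C1CCC(=O)N1Br
Why: Electrophilic aromatic bromination gives one monobromide because the two free ring positions are equivalent and each is ortho/para to a methoxy group.

Step 4
Reactants: 7 (2S)-1-(2-bromo-3,5-dimethoxy-4-methylphenyl)propan-2-ol
Product: 9 (2S)-1-(3,5-dimethoxy-2,4-dimethylphenyl)propan-2-ol, via dilithio species 8 (not isolated)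
Conditions: n-BuLi (2.2 equiv), THF, −78 °C; MeI, −78 °C → 0 °C; then H2O
Reagents that add atoms: n-butyllithium, [Li]CCCC (lithium stays in 8 only); iodomethane, CI
Why: Bromine–lithium exchange followed by alkylation with iodomethane replaces bromine by methyl at a fixed position, with the carbinol stereocentre protected as its lithium alkoxide.

Step 5
Reactants: 9 (2S)-1-(3,5-dimethoxy-2,4-dimethylphenyl)propan-2-ol
Product: 10 5-[(2S)-2-hydroxypropyl]-2,4-dimethylbenzene-1,3-diol
Conditions: BBr3 (4 equiv), CH2Cl2, −78 °C → 0 °C; then H2O, 0 °C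
Reagents that add atoms: none
Why: Lewis-acid ether cleavage with BBr3 removes both aryl methyl ethers by bromide attack at the methyl carbons, while the secondary alcohol is only held as a borate at or below 0 °C and is returned with its configuration on hydrolysis.

Step 6
Reactants: 10 5-[(2S)-2-hydroxypropyl]-2,4-dimethylbenzene-1,3-diol
Product: 12 5-[(2S)-2-(TBSO)propyl]-2,4-dimethylbenzene-1,3-diol, via tris-silyl ether 11 (not isolated)
Conditions: TBSCl (4 equiv), imidazole, DMF, rt; then K2CO3, MeOH, rt → 40 °C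
Reagents that add atoms: tert-butyldimethylsilyl chloride, CC(C)(C)[Si](C)(C)Cl
Why: Exhaustive silylation followed by base-catalysed methanolysis uses the much higher lability of aryl silyl ethers over the secondary alkyl silyl ether, so only the side-chain hydroxyl stays protected.

Step 7
Reactants: 12 5-[(2S)-2-(TBSO)propyl]-2,4-dimethylbenzene-1,3-diol
Product: 13 2,4-dihydroxy-3,5-dimethyl-6-[(2S)-2-(TBSO)propyl]benzaldehyde
Conditions: MgCl2, Et3N, (CH2O)n, THF, 65 °C; cold 1 M HCl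
Reagents that add atoms: paraformaldehyde (formaldehyde unit), C=O
Why: Magnesium-mediated ortho-formylation of a phenol (Casnati–Skattebøl reaction) delivers formaldehyde to the only free ring position, ortho to one hydroxyl and para to the other, under basic conditions that leave the silyl ether intact.

**Pyranone fragment**

Step 8
Reactants: 14 methyl (3R)-3-hydroxybutanoate
Product: 15 methyl (3R)-3-(TBSO)butanoate
Conditions: TBSCl, imidazole, DMF, rt
Reagents that add atoms: tert-butyldimethylsilyl chloride, CC(C)(C)[Si](C)(C)Cl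
Why: Standard O-silylation of a secondary alcohol, which does not involve the chiral-pool stereocentre.

Step 9
Reactants: 15 methyl (3R)-3-(TBSO)butanoate
Product: 16 (3R)-3-(TBSO)-N-methoxy-N-methylbutanamide
Conditions: MeNHOMe·HCl, i-PrMgCl, THF, −20 °C → 0 °C; 1 M HCl
Reagents that add atoms: N,O-dimethylhydroxylamine hydrochloride, CNOC.Cl
Why: Weinreb amide formation by addition of the magnesium amide to the ester proceeds at low temperature without enolisation or β-elimination and gives an acyl donor that cannot over-react.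

Step 10
Reactants: 16 (3R)-3-(TBSO)-N-methoxy-N-methylbutanamide; 17 methyl acetoacetate
Product: 19 methyl (7R)-7-(TBSO)-3,5-dioxooctanoate, via acetoacetate dianion 18 (not isolated)
Conditions: 17 (2.2 equiv), NaH, THF, 0 °C; n-BuLi, 0 °C; then 16, −78 °C → 0 °C; 1 M HCl
Reagents that add atoms: sodium hydride, [Na+].[H-]; n-butyllithium, [Li]CCCC (both metals stay in 18 only)
Why: Claisen-type condensation in which the terminal carbanion of the Weiler dianion acylates on the Weinreb amide, whose chelated tetrahedral intermediate collapses only on work-up, so no double addition occurs and the silyloxy stereocentre is untouched.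

Step 11
Reactants: 19 methyl (7R)-7-(TBSO)-3,5-dioxooctanoate
Product: 20 4-hydroxy-6-[(2R)-2-(TBSO)propyl]-2H-pyran-2-one
Conditions: DBU, toluene, rt → 40 °C; 1 M HCl wash
Reagents that add atoms: none
Why: Base-mediated lactonisation of the enolised 5-ketone oxygen onto the methyl ester gives the 4-hydroxy-2-pyranone, which fixes C3 as the only nucleophilic carbon for the coupling.

**Coupling and end game**

Step 12
Reactants: 13 2,4-dihydroxy-3,5-dimethyl-6-[(2S)-2-(TBSO)propyl]benzaldehyde; 20 4-hydroxy-6-[(2R)-2-(TBSO)propyl]-2H-pyran-2-one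
Product: 22 7-hydroxy-6,8-dimethyl-3-[(5R)-5-(TBSO)-3-oxohexanoyl]-5-[(2S)-2-(TBSO)propyl]-2H-chromen-2-one, via Knoevenagel adduct 21 (not isolated)
Conditions: piperidine (0.2 equiv), EtOH, 70 °C
Reagents that add atoms: none
Why: Knoevenagel-type aldol condensation of the pyranone C3 with the aldehyde gives the arylidene-dione, whose lactone carbonyl is then attacked by the ortho-hydroxyl (translactonisation) to form the coumarin and release the β-diketone, while both stereocentres stay as silyl ethers that do not leave under the weakly basic conditions.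

Step 13
Reactants: 22 7-hydroxy-6,8-dimethyl-3-[(5R)-5-(TBSO)-3-oxohexanoyl]-5-[(2S)-2-(TBSO)propyl]-2H-chromen-2-one
Product: 24 7-hydroxy-5-[(2S)-2-hydroxypropyl]-6,8-dimethyl-3-[(2R)-2-methyl-4-oxo-3,4-dihydro-2H-pyran-6-yl]-2H-chromen-2-one, via desilylated diketone 23 (not isolated)
Conditions: 48% aq HF, MeCN, 0 °C → rt; then TsOH·H2O (cat.), CH2Cl2, rt
Reagents that add atoms: none
Why: Acidic desilylation frees both hydroxyls and the δ-hydroxyl undergoes hemiketalisation/dehydration onto the coumarin-bound ketone (the only six-membered option) to give the vinylogous ester, forming the new C–O bond at the carbonyl carbon so that the (R)-centre is retained.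

**Compound list**
1 | 1-bromo-3,5-dimethoxybenzene | COc1cc(Br)cc(OC)c1 | starting material
2 | (S)-2-methyloxirane | C[C@H]1CO1 | starting material
3 | (3,5-dimethoxyphenyl)magnesium bromide | COc1cc([Mg]Br)cc(OC)c1 | intermediate
4 | (2S)-1-(3,5-dimethoxyphenyl)propan-2-ol | C[C@H](O)Cc1cc(OC)cc(OC)c1 | intermediate
5 | lithium (2S)-1-(4-lithio-3,5-dimethoxyphenyl)propan-2-olate | C[C@H](O[Li])Cc1cc(OC)c([Li])c(OC)c1 | intermediate
6 | (2S)-1-(3,5-dimethoxy-4-methylphenyl)propan-2-ol | C[C@H](O)Cc1cc(OC)c(C)c(OC)c1 | intermediate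
7 | (2S)-1-(2-bromo-3,5-dimethoxy-4-methylphenyl)propan-2-ol | C[C@H](O)Cc1cc(OC)c(C)c(OC)c1Br | intermediate
8 | lithium (2S)-1-(2-lithio-3,5-dimethoxy-4-methylphenyl)propan-2-olate | C[C@H](O[Li])Cc1cc(OC)c(C)c(OC)c1[Li] | intermediate
9 | (2S)-1-(3,5-dimethoxy-2,4-dimethylphenyl)propan-2-ol | C[C@H](O)Cc1cc(OC)c(C)c(OC)c1C | intermediate
10 | 5-[(2S)-2-hydroxypropyl]-2,4-dimethylbenzene-1,3-diol | C[C@H](O)Cc1cc(O)c(C)c(O)c1C | intermediate
11 | 1,3-bis(TBSO)-2,4-dimethyl-5-[(2S)-2-(TBSO)propyl]benzene | C[C@H](O[Si](C)(C)C(C)(C)C)Cc1cc(O[Si](C)(C)C(C)(C)C)c(C)c(O[Si](C)(C)C(C)(C)C)c1C | intermediate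
12 | 5-[(2S)-2-(TBSO)propyl]-2,4-dimethylbenzene-1,3-diol | C[C@H](O[Si](C)(C)C(C)(C)C)Cc1cc(O)c(C)c(O)c1C | intermediate
13 | 2,4-dihydroxy-3,5-dimethyl-6-[(2S)-2-(TBSO)propyl]benzaldehyde | C[C@H](O[Si](C)(C)C(C)(C)C)Cc1c(C=O)c(O)c(C)c(O)c1C | intermediate
14 | methyl (3R)-3-hydroxybutanoate | C[C@@H](O)CC(=O)OC | starting material
15 | methyl (3R)-3-(TBSO)butanoate | C[C@@H](O[Si](C)(C)C(C)(C)C)CC(=O)OC | intermediate
16 | (3R)-3-(TBSO)-N-methoxy-N-methylbutanamide | C[C@@H](O[Si](C)(C)C(C)(C)C)CC(=O)N(C)OC | intermediate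
17 | methyl acetoacetate | CC(=O)CC(=O)OC | starting material
18 | sodium lithium 1,3-dianion of methyl acetoacetate (carbanions at C2 and C4) | [CH2-]C(=O)[CH-]C(=O)OC.[Na+].[Li+] | intermediate
19 | methyl (7R)-7-(TBSO)-3,5-dioxooctanoate | C[C@@H](O[Si](C)(C)C(C)(C)C)CC(=O)CC(=O)CC(=O)OC | intermediate
20 | 4-hydroxy-6-[(2R)-2-(TBSO)propyl]-2H-pyran-2-one | C[C@@H](O[Si](C)(C)C(C)(C)C)Cc1cc(O)cc(=O)o1 | intermediate
21 | 3-{2,4-dihydroxy-3,5-dimethyl-6-[(2S)-2-(TBSO)propyl]benzylidene}-6-[(2R)-2-(TBSO)propyl]-2H-pyran-2,4(3H)-dione | C[C@H](O[Si](C)(C)C(C)(C)C)Cc1c(C=C2C(=O)C=C(C[C@@H](C)O[Si](C)(C)C(C)(C)C)OC2=O)c(O)c(C)c(O)c1C | intermediate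
22 | 7-hydroxy-6,8-dimethyl-3-[(5R)-5-(TBSO)-3-oxohexanoyl]-5-[(2S)-2-(TBSO)propyl]-2H-chromen-2-one | Cc1c(O)c(C)c2oc(=O)c(C(=O)CC(=O)C[C@@H](C)O[Si](C)(C)C(C)(C)C)cc2c1C[C@H](C)O[Si](C)(C)C(C)(C)C | intermediate
23 | 7-hydroxy-3-[(5R)-5-hydroxy-3-oxohexanoyl]-5-[(2S)-2-hydroxypropyl]-6,8-dimethyl-2H-chromen-2-one | Cc1c(O)c(C)c2oc(=O)c(C(=O)CC(=O)C[C@@H](C)O)cc2c1C[C@H](C)O | intermediate
24 | 7-hydroxy-5-[(2S)-2-hydroxypropyl]-6,8-dimethyl-3-[(2R)-2-methyl-4-oxo-3,4-dihydro-2H-pyran-6-yl]-2H-chromen-2-one | Cc1c(O)c(C)c2oc(=O)c(C3=CC(=O)C[C@@H](C)O3)cc2c1C[C@H](C)O | target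

**Summary**
Total step count: 13. Longest linear sequence: 9 steps (steps 1–7, 12 and 13, from 1-bromo-3,5-dimethoxybenzene).

**Steps most likely to fail**

Step 12. The aldehyde is hindered and electron-rich, and the arylidene intermediate can take up a second pyranone instead of lactonising. The fallback sets out from 13 and comes back to the route at 23.
- 13 is condensed with methyl acetoacetate 17 (piperidine cat., EtOH, 50 °C; Knoevenagel condensation and lactonisation) to give 3-acetyl-7-hydroxy-6,8-dimethyl-5-[(2S)-2-(TBSO)propyl]-2H-chromen-2-one F1.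
- Its phenol is silylated (TBSCl, imidazole, DMF) to 3-acetyl-7-(TBSO)-6,8-dimethyl-5-[(2S)-2-(TBSO)propyl]-2H-chromen-2-one F2.
- In parallel 16 is reduced (i-Bu2AlH, THF, −78 °C) to (3R)-3-(TBSO)butanal F3.
- The lithium enolate of F2 (LiN(SiMe3)2, THF, −78 °C) adds to F3 in an intermolecular aldol reaction to give 7-(TBSO)-3-[(5R)-5-(TBSO)-3-hydroxyhexanoyl]-6,8-dimethyl-5-[(2S)-2-(TBSO)propyl]-2H-chromen-2-one F4, as both carbinol epimers, which is of no consequence.
- Dess–Martin periodinane oxidises F4 to 7-(TBSO)-6,8-dimethyl-3-[(5R)-5-(TBSO)-3-oxohexanoyl]-5-[(2S)-2-(TBSO)propyl]-2H-chromen-2-one F5.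
- The conditions of step 13 strip all three silyl groups from F5 to give 23, which closes to 24.

Step 7. The very electron-rich resorcinol may give diarylmethane or benzyl ether by-products in the magnesium-mediated formylation. The fallback sets out from 12 and comes back at 23, replacing electrophilic formylation by directed ortho-lithiation.
- 12 is protected (MOMCl, i-Pr2NEt, CH2Cl2) as 1,3-bis(methoxymethoxy)-2,4-dimethyl-5-[(2S)-2-(TBSO)propyl]benzene F6.
- The only ring C–H, ortho to a methoxymethoxy group, is lithiated (n-BuLi, TMEDA, THF, 0 °C) and quenched with DMF to give 2,4-bis(methoxymethoxy)-3,5-dimethyl-6-[(2S)-2-(TBSO)propyl]benzaldehyde F7.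
- Chelation-assisted cleavage of the acetal next to the formyl group (MgBr2·OEt2, Et2O, rt) gives 2-hydroxy-4-(methoxymethoxy)-3,5-dimethyl-6-[(2S)-2-(TBSO)propyl]benzaldehyde F8.
- F8 is condensed with 20 under the conditions of step 12 to give 7-(methoxymethoxy)-6,8-dimethyl-3-[(5R)-5-(TBSO)-3-oxohexanoyl]-5-[(2S)-2-(TBSO)propyl]-2H-chromen-2-one F9.
- HCl in MeOH (rt → 40 °C) removes the acetal and both silyl groups to give 23, which closes to 24.

Step 10. The dianion can be quenched by proton transfer, and the tautomeric dioxo ester is awkward to purify. The fallback sets out from 15 and comes back at 20, bypassing 19.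
- 15 is saponified (LiOH, THF/H2O, 0 °C) to (3R)-3-(TBSO)butanoic acid F10.
- F10 is coupled with 1H-benzotriazole (EDC·HCl, CH2Cl2) to give 1-[(3R)-3-(TBSO)butanoyl]-1H-benzotriazole F11.
- The lithium dienolate of commercial 2,2,6-trimethyl-4H-1,3-dioxin-4-one (LiN(i-Pr)2, THF, −78 °C) is C-acylated by F11 to give 6-[(4R)-4-(TBSO)-2-oxopentyl]-2,2-dimethyl-4H-1,3-dioxin-4-one F12.
- Heating F12 in toluene at 110 °C generates the acylketene, which cyclises to 20 under neutral conditions.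

**Further compounds**
F1 | step 12 | 3-acetyl-7-hydroxy-6,8-dimethyl-5-[(2S)-2-(TBSO)propyl]-2H-chromen-2-one | Cc1c(O)c(C)c2oc(=O)c(C(C)=O)cc2c1C[C@H](C)O[Si](C)(C)C(C)(C)C
F2 | step 12 | 3-acetyl-7-(TBSO)-6,8-dimethyl-5-[(2S)-2-(TBSO)propyl]-2H-chromen-2-one | Cc1c(O[Si](C)(C)C(C)(C)C)c(C)c2oc(=O)c(C(C)=O)cc2c1C[C@H](C)O[Si](C)(C)C(C)(C)C
F3 | step 12 | (3R)-3-(TBSO)butanal | C[C@@H](O[Si](C)(C)C(C)(C)C)CC=O
F4 | step 12 | 7-(TBSO)-3-[(5R)-5-(TBSO)-3-hydroxyhexanoyl]-6,8-dimethyl-5-[(2S)-2-(TBSO)propyl]-2H-chromen-2-one | Cc1c(O[Si](C)(C)C(C)(C)C)c(C)c2oc(=O)c(C(=O)CC(O)C[C@@H](C)O[Si](C)(C)C(C)(C)C)cc2c1C[C@H](C)O[Si](C)(C)C(C)(C)C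
F5 | step 12 | 7-(TBSO)-6,8-dimethyl-3-[(5R)-5-(TBSO)-3-oxohexanoyl]-5-[(2S)-2-(TBSO)propyl]-2H-chromen-2-one | Cc1c(O[Si](C)(C)C(C)(C)C)c(C)c2oc(=O)c(C(=O)CC(=O)C[C@@H](C)O[Si](C)(C)C(C)(C)C)cc2c1C[C@H](C)O[Si](C)(C)C(C)(C)C
F6 | step 7 | 1,3-bis(methoxymethoxy)-2,4-dimethyl-5-[(2S)-2-(TBSO)propyl]benzene | C[C@H](O[Si](C)(C)C(C)(C)C)Cc1cc(OCOC)c(C)c(OCOC)c1C
F7 | step 7 | 2,4-bis(methoxymethoxy)-3,5-dimethyl-6-[(2S)-2-(TBSO)propyl]benzaldehyde | C[C@H](O[Si](C)(C)C(C)(C)C)Cc1c(C=O)c(OCOC)c(C)c(OCOC)c1C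
F8 | step 7 | 2-hydroxy-4-(methoxymethoxy)-3,5-dimethyl-6-[(2S)-2-(TBSO)propyl]benzaldehyde | C[C@H](O[Si](C)(C)C(C)(C)C)Cc1c(C=O)c(O)c(C)c(OCOC)c1C
F9 | step 7 | 7-(methoxymethoxy)-6,8-dimethyl-3-[(5R)-5-(TBSO)-3-oxohexanoyl]-5-[(2S)-2-(TBSO)propyl]-2H-chromen-2-one | Cc1c(OCOC)c(C)c2oc(=O)c(C(=O)CC(=O)C[C@@H](C)O[Si](C)(C)C(C)(C)C)cc2c1C[C@H](C)O[Si](C)(C)C(C)(C)C
F10 | step 10 | (3R)-3-(TBSO)butanoic acid | C[C@@H](O[Si](C)(C)C(C)(C)C)CC(=O)O
F11 | step 10 | 1-[(3R)-3-(TBSO)butanoyl]-1H-benzotriazole | C[C@@H](O[Si](C)(C)C(C)(C)C)CC(=O)n1nnc2ccccc21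
F12 | step 10 | 6-[(4R)-4-(TBSO)-2-oxopentyl]-2,2-dimethyl-4H-1,3-dioxin-4-one | C[C@@H](O[Si](C)(C)C(C)(C)C)CC(=O)CC1=CC(=O)OC(C)(C)O1
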